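**Assumption:** (R)-(+)-citronellol, 2-methylcyclohex-2-en-1-one and methyl methacrylate are bought. Positions are given in halimane numbering (C1–C20; ring A = C1–C5, C10; ring B = C5–C10). For the two chiral catalysts (steps 4 and 7) the antipode that gives the drawn configuration is fixed by one screen each.

## Retrosynthetic overview

1. Key bond C2–O: the enone oxygen is put in last by allylic C–H oxygenation of methyl 15-acetoxy-ent-halim-1(10)-en-18-oate. Leaving C2 unoxidised until then is what lets ring A come from an oxygen-free diene with the correct regiochemistry.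
2. Ring A (C2–C3 and C4–C5 bonds, stereocentres C4 and C5): catalyst-controlled exo Diels–Alder reaction of a ring B vinylcyclohexene with methyl methacrylate.
3. The diene comes from the ring B ketone by enol triflate formation and Stille vinylation.
4. C8 and C9: one-pot asymmetric conjugate methylation of 2-methylcyclohex-2-enone and enolate alkylation with a C5 iodide.
5. The iodide (C13) comes from (R)-citronellol by oxidative cleavage and iododecarboxylation. Ring B is bought; ring A is the only ring formed.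

## Route

**Step 1**
Reactants: 1 (R)-(+)-citronellol, (3R)-3,7-dimethyloct-6-en-1-ol
Product: 2 tert-butyl{[(3R)-3,7-dimethyloct-6-en-1-yl]oxy}dimethylsilane
Conditions: TBSCl, imidazole, DMF, 0 °C → rt
Reagents that add atoms: tert-butyldimethylsilyl chloride, CC(C)(C)[Si](C)(C)Cl
Why: O-silylation of a primary alcohol (silyl ether protection), chosen because the C15 oxygen must pass the Grignard, enolate and KHMDS steps, which an acetate would not.

**Step 2**
Reactants: 2 tert-butyl{[(3R)-3,7-dimethyloct-6-en-1-yl]oxy}dimethylsilane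
Product: 4 (4R)-6-[(tert-butyldimethylsilyl)oxy]-4-methylhexanoic acid, via aldehyde 3 (not isolated)
Conditions: RuCl3·xH2O (2 mol %), NaIO4 (4 equiv), MeCN/EtOAc/pH 7 phosphate buffer, 0 °C → rt
Reagents that add atoms: sodium periodate, [Na+].[O-]I(=O)(=O)=O; water, O
Why: RuO4 made in situ cleaves the trisubstituted olefin to acetone and aldehyde 3 and oxidises 3 on to the acid (oxidative alkene cleavage), with the remote stereocentre untouched.

**Step 3**
Reactants: 4 (4R)-6-[(tert-butyldimethylsilyl)oxy]-4-methylhexanoic acid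
Product: 6 tert-butyl{[(3S)-5-iodo-3-methylpentyl]oxy}dimethylsilane, via acyl hypoiodite 5 (not isolated)
Conditions: PhI(OAc)2 (1.1 equiv), I2 (1.0 equiv), cyclohexane, hν (tungsten lamp), reflux
Reagents that add atoms: iodine, I-I
Why: Iododecarboxylation (Hunsdiecker-type, Suárez conditions): O–I homolysis of 5, loss of CO2 and iodine capture of the primary radical remove the one surplus carbon; the descriptor changes to S only through the priority rules.

**Step 4**
Reactants: 7 2-methylcyclohex-2-en-1-one; 6 tert-butyl{[(3S)-5-iodo-3-methylpentyl]oxy}dimethylsilane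
Product: 9 (2S,3R)-2-{(3R)-5-[(tert-butyldimethylsilyl)oxy]-3-methylpentyl}-2,3-dimethylcyclohexan-1-one, via magnesium enolate 8 (not isolated)
Conditions: MeMgBr (1.1 equiv), Cu(OTf)2 (3 mol %), chiral hydroxyalkyl imidazolinium salt (NHC precursor, 4 mol %), Et2O, −30 °C; then 6 (1.3 equiv), HMPA, THF, −30 °C → rt
Reagents that add atoms: methylmagnesium bromide, C[Mg]Br
Why: Copper–NHC-catalysed asymmetric conjugate addition sets C8 (R) under ligand control and leaves the regiodefined tetrasubstituted enolate 8, which the primary iodide alkylates (SN2) anti to the neighbouring C8 methyl, so C9 (S) forms with the two methyls cis and the chain trans to the C8 methyl (tandem conjugate addition–enolate alkylation).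

**Step 5**
Reactants: 9 (2S,3R)-2-{(3R)-5-[(tert-butyldimethylsilyl)oxy]-3-methylpentyl}-2,3-dimethylcyclohexan-1-one
Product: 11 (5R,6S)-6-{(3R)-5-[(tert-butyldimethylsilyl)oxy]-3-methylpentyl}-5,6-dimethylcyclohex-1-en-1-yl trifluoromethanesulfonate, via potassium enolate 10 (not isolated)
Conditions: KHMDS, THF, −78 °C; then PhNTf2, −78 → 0 °C
Reagents that add atoms: N-phenylbis(trifluoromethanesulfonimide), O=S(=O)(N(c1ccccc1)S(=O)(=O)C(F)(F)F)C(F)(F)F
Why: C9 is quaternary, so enolisation can only go towards C5, and the potassium enolate is O-sulfonylated (enol triflate formation) without touching a stereocentre.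

**Step 6**
Reactants: 11 (5R,6S)-6-{(3R)-5-[(tert-butyldimethylsilyl)oxy]-3-methylpentyl}-5,6-dimethylcyclohex-1-en-1-yl trifluoromethanesulfonate
Product: 12 tert-butyl({(3R)-5-[(1S,6R)-2-ethenyl-1,6-dimethylcyclohex-2-en-1-yl]-3-methylpentyl}oxy)dimethylsilane
Conditions: tributyl(vinyl)stannane, Pd(PPh3)4 (5 mol %), LiCl (3 equiv), THF, 65 °C
Reagents that add atoms: tributyl(vinyl)stannane, C=C[Sn](CCCC)(CCCC)CCCC
Why: Stille coupling (oxidative addition of the enol triflate to zerovalent palladium, chloride-assisted transmetalation, reductive elimination) gives the C5=C10–C1=C2 diene next to the quaternary centre.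

**Step 7**
Reactants: 12 tert-butyl({(3R)-5-[(1S,6R)-2-ethenyl-1,6-dimethylcyclohex-2-en-1-yl]-3-methylpentyl}oxy)dimethylsilane; 13 methyl methacrylate
Product: 14 methyl (1S,5S,6R,8aS)-5-{(3R)-5-[(tert-butyldimethylsilyl)oxy]-3-methylpentyl}-1,5,6-trimethyl-1,2,3,5,6,7,8,8a-octahydronaphthalene-1-carboxylate
Conditions: chiral IDPi (imidodiphosphorimidate) acid (3 mol %) pre-silylated with allyltrimethylsilane (6 mol %), 13 (3 equiv), toluene, −60 → −30 °C
Reagents that add atoms: none
Why: Proposed new method: the ion pair Me3Si+·IDPi− O-silylates methyl methacrylate to a strongly LUMO-lowered silyloxycarbenium ion held inside the confined chiral anion, which leaves only the Re face of its α-carbon open; the unhindered vinyl terminus C2 of 12 bonds first to the β-CH2 (asynchronous [4+2], the same "ortho" regiochemistry that 6,6-dialkyl-1-vinylcyclohexenes show with α-methyl dienophiles), the bulky silylated ester stays exo to avoid the C9 quaternary centre (methyl endo, so CO2Me ends cis to H5), and with the dienophile face fixed the exo mode can only use the diene face anti to the C11 chain, which sets C4 (S) and C5 (S) by catalyst control over the weak intrinsic bias of the diene, while silyl transfer from the adduct to fresh methacrylate turns the cycle over; closest known reaction type: chiral silylium (IDPi) Lewis acid catalysed enantioselective Diels–Alder reactions of simple α,β-unsaturated methyl esters with cyclopentadiene and unactivated dienes, not yet shown for an α-branched acrylate that creates a quaternary centre or for catalyst-controlled diastereoselection on a hindered chiral semicyclic diene.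

**Step 8**
Reactants: 14 methyl (1S,5S,6R,8aS)-5-{(3R)-5-[(tert-butyldimethylsilyl)oxy]-3-methylpentyl}-1,5,6-trimethyl-1,2,3,5,6,7,8,8a-octahydronaphthalene-1-carboxylate
Product: 16 methyl (1S,5S,6R,8aS)-5-[(3R)-5-acetoxy-3-methylpentyl]-1,5,6-trimethyl-1,2,3,5,6,7,8,8a-octahydronaphthalene-1-carboxylate, via alkoxide 15 (not isolated)
Conditions: TBAF, THF, 0 °C → rt; then Ac2O, DMAP (cat.), rt
Reagents that add atoms: acetic anhydride, CC(=O)OC(C)=O
Why: Fluoride cleaves the Si–O bond and the liberated alkoxide is acetylated in the same flask (desilylation then O-acylation), installing the natural C15 acetate once all strongly basic steps are over.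

**Step 9**
Reactants: 16 methyl (1S,5S,6R,8aS)-5-[(3R)-5-acetoxy-3-methylpentyl]-1,5,6-trimethyl-1,2,3,5,6,7,8,8a-octahydronaphthalene-1-carboxylate
Product: 18 methyl (1S,5S,6R,8aS)-5-[(3R)-5-acetoxy-3-methylpentyl]-1,5,6-trimethyl-3-oxo-1,2,3,5,6,7,8,8a-octahydronaphthalene-1-carboxylate (CNP0250576.1), via allylic peroxide 17 (not isolated)
Conditions: Rh2(cap)4, dirhodium tetrakis(caprolactamate) (1 mol %), tBuOOH (70 % aq, 5 equiv), CH2Cl2, 40 °C
Reagents that add atoms: tert-butyl hydroperoxide, CC(C)(C)OO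
Why: Allylic C–H oxidation: tert-butylperoxyl radicals abstract the only unhindered secondary allylic hydrogen (C2–H; C5–H is tertiary and screened by quaternary C4, C9 has none), the allyl radical is trapped at C2 as peroxide 17 and loss of tert-butanol gives the conjugated Δ1(10)-2-one, so the new C2–O bond completes the target with C4, C5, C8, C9 and C13 untouched.

## Compound list

1 | (R)-(+)-citronellol, (3R)-3,7-dimethyloct-6-en-1-ol | C[C@H](CCC=C(C)C)CCO | starting material
2 | tert-butyl{[(3R)-3,7-dimethyloct-6-en-1-yl]oxy}dimethylsilane | C[C@H](CCC=C(C)C)CCO[Si](C)(C)C(C)(C)C | intermediate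
3 | (4R)-6-[(tert-butyldimethylsilyl)oxy]-4-methylhexanal | C[C@H](CCC=O)CCO[Si](C)(C)C(C)(C)C | intermediate
4 | (4R)-6-[(tert-butyldimethylsilyl)oxy]-4-methylhexanoic acid | C[C@H](CCC(=O)O)CCO[Si](C)(C)C(C)(C)C | intermediate
5 | (4R)-6-[(tert-butyldimethylsilyl)oxy]-4-methylhexanoyl hypoiodite | C[C@H](CCC(=O)OI)CCO[Si](C)(C)C(C)(C)C | intermediate
6 | tert-butyl{[(3S)-5-iodo-3-methylpentyl]oxy}dimethylsilane | C[C@H](CCI)CCO[Si](C)(C)C(C)(C)C | intermediate
7 | 2-methylcyclohex-2-en-1-one | CC1=CCCCC1=O | starting material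
8 | bromomagnesium (3R)-2,3-dimethylcyclohex-1-en-1-olate | Br[Mg]OC1=C(C)[C@H](C)CCC1 | intermediate
9 | (2S,3R)-2-{(3R)-5-[(tert-butyldimethylsilyl)oxy]-3-methylpentyl}-2,3-dimethylcyclohexan-1-one | O=C1CCC[C@@H](C)[C@]1(C)CC[C@@H](C)CCO[Si](C)(C)C(C)(C)C | intermediate
10 | potassium (5R,6S)-6-{(3R)-5-[(tert-butyldimethylsilyl)oxy]-3-methylpentyl}-5,6-dimethylcyclohex-1-en-1-olate | [K+].[O-]C1=CCC[C@@H](C)[C@]1(C)CC[C@@H](C)CCO[Si](C)(C)C(C)(C)C | intermediate
11 | (5R,6S)-6-{(3R)-5-[(tert-butyldimethylsilyl)oxy]-3-methylpentyl}-5,6-dimethylcyclohex-1-en-1-yl trifluoromethanesulfonate | O=S(=O)(OC1=CCC[C@@H](C)[C@]1(C)CC[C@@H](C)CCO[Si](C)(C)C(C)(C)C)C(F)(F)F | intermediate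
12 | tert-butyl({(3R)-5-[(1S,6R)-2-ethenyl-1,6-dimethylcyclohex-2-en-1-yl]-3-methylpentyl}oxy)dimethylsilane | C=CC1=CCC[C@@H](C)[C@]1(C)CC[C@@H](C)CCO[Si](C)(C)C(C)(C)C | intermediate
13 | methyl methacrylate | COC(=O)C(C)=C | starting material
14 | methyl (1S,5S,6R,8aS)-5-{(3R)-5-[(tert-butyldimethylsilyl)oxy]-3-methylpentyl}-1,5,6-trimethyl-1,2,3,5,6,7,8,8a-octahydronaphthalene-1-carboxylate (15-silyl ether of methyl 15-hydroxy-ent-halim-1(10)-en-18-oate) | COC(=O)[C@@]1(C)CCC=C2[C@@H]1CC[C@@H](C)[C@]2(C)CC[C@@H](C)CCO[Si](C)(C)C(C)(C)C | intermediate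
15 | tetrabutylammonium alkoxide of methyl (1S,5S,6R,8aS)-5-[(3R)-5-hydroxy-3-methylpentyl]-1,5,6-trimethyl-1,2,3,5,6,7,8,8a-octahydronaphthalene-1-carboxylate | CCCC[N+](CCCC)(CCCC)CCCC.COC(=O)[C@@]1(C)CCC=C2[C@@H]1CC[C@@H](C)[C@]2(C)CC[C@@H](C)CC[O-] | intermediate
16 | methyl (1S,5S,6R,8aS)-5-[(3R)-5-acetoxy-3-methylpentyl]-1,5,6-trimethyl-1,2,3,5,6,7,8,8a-octahydronaphthalene-1-carboxylate (methyl 15-acetoxy-ent-halim-1(10)-en-18-oate) | COC(=O)[C@@]1(C)CCC=C2[C@@H]1CC[C@@H](C)[C@]2(C)CC[C@@H](C)CCOC(C)=O | intermediate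
17 | methyl (1S,5S,6R,8aS)-5-[(3R)-5-acetoxy-3-methylpentyl]-3-(tert-butylperoxy)-1,5,6-trimethyl-1,2,3,5,6,7,8,8a-octahydronaphthalene-1-carboxylate (both C3 epimers, halimane C2) | COC(=O)[C@@]1(C)CC(OOC(C)(C)C)C=C2[C@@H]1CC[C@@H](C)[C@]2(C)CC[C@@H](C)CCOC(C)=O | intermediate
18 | methyl (1S,5S,6R,8aS)-5-[(3R)-5-acetoxy-3-methylpentyl]-1,5,6-trimethyl-3-oxo-1,2,3,5,6,7,8,8a-octahydronaphthalene-1-carboxylate | COC(=O)[C@@]1(C)CC(=O)C=C2[C@@H]1CC[C@@H](C)[C@]2(C)CC[C@@H](C)CCOC(C)=O | target

## Step count and risks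

Total steps: 9. Longest linear sequence: 9 (steps 1–9 from 1); the ring B building block 7 enters at step 4 (6 steps from 7).

**Step 7 (new method, highest risk).** The silylium catalyst may not engage the hindered diene with an α-branched ester, or may give the endo adduct (C5 epimer, same C4) or the exo adduct on the other diene face (4R,5R). The diene itself has little facial bias, so selectivity rests entirely on the catalyst. The fallback sets out from 12 and comes back at 14 and uses known chemistry. Diene 12 and methacrolein react under a triflimide-activated chiral oxazaborolidinium cation (CH2Cl2, −78 °C), the established enantioselective exo Diels–Alder system for this α-methyl enal, to give (1S,5S,6R,8aS)-5-{(3R)-5-[(tert-butyldimethylsilyl)oxy]-3-methylpentyl}-1,5,6-trimethyl-1,2,3,5,6,7,8,8a-octahydronaphthalene-1-carbaldehyde F3. Pinnick oxidation (NaClO2, NaH2PO4, 2-methyl-2-butene, tBuOH/H2O) gives the corresponding 1-carboxylic acid F4, and TMSCHN2 in toluene/MeOH gives 14. This costs two extra steps, and any diastereomers are separated at the acid stage.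

**Step 4.** The quaternary centre is made with an unactivated primary iodide on a magnesium enolate, which may be slow and give proton transfer or low dr. The conjugate addition is expected at about 90 % ee, so the minor core enantiomer travels as a diastereomer and is removed at 14 or 16. The fallback sets out from 8 and comes back at 9. It replaces the in-situ magnesium enolate by an isolated enol silane and a salt-free lithium enolate. Enolate 8 is quenched with TMSCl/Et3N to give [(3R)-2,3-dimethylcyclohex-1-en-1-yl]oxy(trimethyl)silane F1, which is purified. MeLi (THF, 0 °C) releases lithium (3R)-2,3-dimethylcyclohex-1-en-1-olate F2, which is alkylated with 6 in THF/HMPA (−40 °C → rt) to give 9 with the same anti selectivity.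

**Step 9.** Competing abstraction of the tertiary allylic C5–H (leading to 1-oxo-Δ5(10) products) or over-oxidation could lower the yield. The fallback sets out from 16 and comes back at 18. It replaces radical C–H abstraction by a regiodefined epoxide/allylic-transposition sequence. mCPBA (CH2Cl2, NaHCO3) gives the 1,10-epoxide of 16 F5. PhSeSePh/NaBH4 in EtOH opens it at the secondary carbon C1 to the 1-phenylselanyl-10-hydroxy compound F6. H2O2 (THF, 0 °C → rt) gives the selenoxide F7, whose syn-elimination away from the carbinol carbon gives the tertiary allylic alcohol methyl 15-acetoxy-10-hydroxy-ent-halim-1-en-18-oate F8. Pyridinium chlorochromate (CH2Cl2, rt) effects the Dauben–Babler oxidative 1,3-transposition to 18. The new centres at C1/C10 are lost again, so both epoxide faces converge.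

## Further compounds

F1 | step 4 | [(3R)-2,3-dimethylcyclohex-1-en-1-yl]oxy(trimethyl)silane | C[Si](C)(C)OC1=C(C)[C@H](C)CCC1
F2 | step 4 | lithium (3R)-2,3-dimethylcyclohex-1-en-1-olate | [Li+].[O-]C1=C(C)[C@H](C)CCC1
F3 | step 7 | (1S,5S,6R,8aS)-5-{(3R)-5-[(tert-butyldimethylsilyl)oxy]-3-methylpentyl}-1,5,6-trimethyl-1,2,3,5,6,7,8,8a-octahydronaphthalene-1-carbaldehyde | O=C[C@@]1(C)CCC=C2[C@@H]1CC[C@@H](C)[C@]2(C)CC[C@@H](C)CCO[Si](C)(C)C(C)(C)C
F4 | step 7 | (1S,5S,6R,8aS)-5-{(3R)-5-[(tert-butyldimethylsilyl)oxy]-3-methylpentyl}-1,5,6-trimethyl-1,2,3,5,6,7,8,8a-octahydronaphthalene-1-carboxylic acid | OC(=O)[C@@]1(C)CCC=C2[C@@H]1CC[C@@H](C)[C@]2(C)CC[C@@H](C)CCO[Si](C)(C)C(C)(C)C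
F5 | step 9 | methyl 15-acetoxy-1,10-epoxy-ent-haliman-18-oate (C1/C10 epoxide epimers, other centres as in 16) | COC(=O)[C@@]1(C)CCC2OC23[C@@H]1CC[C@@H](C)[C@]3(C)CC[C@@H](C)CCOC(C)=O
F6 | step 9 | methyl 15-acetoxy-10-hydroxy-1-(phenylselanyl)-ent-haliman-18-oate (C1/C10 epimers, other centres as in 16) | COC(=O)[C@@]1(C)CCC([Se]c3ccccc3)C2(O)[C@@H]1CC[C@@H](C)[C@]2(C)CC[C@@H](C)CCOC(C)=O
F7 | step 9 | selenoxide of F6, methyl 15-acetoxy-10-hydroxy-1-(phenylseleninyl)-ent-haliman-18-oate | COC(=O)[C@@]1(C)CCC([Se](=O)c3ccccc3)C2(O)[C@@H]1CC[C@@H](C)[C@]2(C)CC[C@@H](C)CCOC(C)=O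
F8 | step 9 | methyl 15-acetoxy-10-hydroxy-ent-halim-1-en-18-oate (C10 epimers, other centres as in 16) | COC(=O)[C@@]1(C)CC=CC2(O)[C@@H]1CC[C@@H](C)[C@]2(C)CC[C@@H](C)CCOC(C)=O
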